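The pitfall is to rank these flasks by the E.X each one makes and forget that X.E.Q, the other term of the asked share, keeps draining through the wait.

    E + Q → E.Q (k1 = 1.4 × 10⁻⁴ L mol⁻¹ s⁻¹)
    X + E.Q ⇌ X.E.Q (K2 = 1.8 L mol⁻¹, k2 = 2.2 × 10⁻⁵ L mol⁻¹ s⁻¹)
    E + X → E.X (k3 = 3.3 × 10⁻⁶ L mol⁻¹ s⁻¹)
    E.Q → G (k4 = 6.4 × 10⁻⁶ s⁻¹)
    E ⇌ Z (K5 = 0.63, k5 = 3.3 × 10⁻⁵ s⁻¹)

in all of them: Q 0.200 M; time 8.0 d

| flask | E | X | remark |
|---|---|---|---|
| midnight | 0.10 M | 0.200 M (fed, over 40 h) | all else is in the flask from the start; the feed brings no volume worth counting |
| spring | 0.10 M (fed, over 40 h) | 0.200 M | all else is in the flask from the start; the feed brings no volume worth counting |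
| autumn | 0.10 M | 0.200 M (in portions, 4, over 40 h) | first portion at the start, last at 40 h |
| winter | 0.10 M | 0.200 M | everything together at the start |

1. the best flask by share of X.E.Q in X.E.Q plus E.X; "all alike" if 1.5 percentage points covers them all (midnight / spring / autumn / winter / all alike)
2. share of X.E.Q in X.E.Q plus E.X at the end, midnight
3. share of X.E.Q in X.E.Q plus E.X at the end, spring
4. share of X.E.Q in X.E.Q plus E.X at the end, autumn
5. share of X.E.Q in X.E.Q plus E.X at the end, winter

I built winter up one process at a time. With E + Q and E + X running at the charged concentrations, E went to E.Q 42 times as fast as to E.X at the start, so holding that ratio gave E.X 2.33% of the E charged. But c(Q) falls as Q works, so I divided the two rates and integrated over the Q used. That gave the leak 0.00471 M, the E.X made while c(Q) falls by a factor of e with c(X) as charged; the charged c(X) over the leak is the selectivity factor of the two E steps, 42.4. E, at 0.10 M against 0.200 M of Q, is the limiting reagent, so I let c(Q) drop by 0.10 M and reckoned E.X at 0.00327 M, which is 3.27% of the E charged.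

Next came E ⇌ Z. It relaxes in 0.0940 d, faster than the 0.29 d of E + Q, so I took it as settled at once, leaving 61.3% of the E free. Both routes draw on free E, so the leak stayed as it was, but the mean stay of E, reckoned at the midway c(Q), stretched to 0.898 d.

Then came binding and drain. The binding runs on at 4.40 × 10⁻⁶ s⁻¹ and off at 1.22 × 10⁻⁵ s⁻¹, and with E.Q → G they form a linear pair whose slow root is 4.14 × 10⁻⁶ s⁻¹. In that mode X.E.Q has an amplitude of 29.9% of the E.Q formed, so I reckoned winter to hold 0.00227 M of X.E.Q at the end, a share of 41.0%.

Feeding X over 40 h puts c(X) at 53.9% of its charge at the mean stay, so for midnight I scaled E.X to 0.00176 M and kept X.E.Q, for a share of 56.3%. I put autumn just below that. Spring keeps the leak, but its E arrives 20.0 h later on average, which gives 48.4%.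

The forecast gave 51%, 47%, 48% and 42% for midnight, spring, autumn and winter, with my winner midnight but a lower midnight than mine, on the ground that "Holding X back while E is being consumed (midnight, then autumn) cuts E.X most".

The simulation gave 61.1%, 51.3%, 58.6% and 43.8% in that order, and the best flask was midnight.

Winter ended with 51.6% of its Q, and the leak over that fall gives 3.12% of the E charged, against 3.01% of E.X in the flask. The neighbour is winter cut to 0.050 M of Q, and those 0.500 equiv of Q make Q the limiting reagent: it ended at 4.13% of its charge, with 23.1% of the E still there. The same leak over that longer fall gives 15.0% of the E charged. The neighbour held 14.3% of the E charged as E.X, and its share was 10.0%.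

All constants are invented; the result is computed.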